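**Retrosynthetic overview**
1. Schisandrone (15; 2S,3S,4R; 2‑Me/3‑Me cis, 3‑Me/4‑Ar trans) ⇐ 7‑O‑pivalate 14 ⇐ C4–aryl bond by Cu‑catalysed benzylic C–H arylation of tetralone 10 with boronic acid 13 (sets C4 anti to the 3‑Me).
2. Tetralone 10 ⇐ Friedel–Crafts acylation (C1–C8a) of acid 9 ⇐ benzylic deoxygenation of keto acid 8.
3. Keto acid 8 ⇐ Rh‑catalysed enantioselective desymmetrising acyl coupling (C4–C4a) of the arylzinc from 4 with meso anhydride 7; this sets C2 and C3, and the cis relationship comes from the meso compound.
4. Fragments: 4 from catechol (3 steps), 7 from maleic anhydride (2 steps), 13 from catechol (3 steps).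
5. Rings: A and C come from catechol; ring B is the only ring built (step 8).

The t‑Bu‑PHOX antipode in step 6 is chosen to deliver the (2S,3R) acid.

---

**Step 1**
Reactants: 1 catechol
Product: 2 guaiacol (2‑methoxyphenol)
Conditions: MeI (1.0 equiv), K2CO3 (1.0 equiv), acetone, reflux; NaOH extraction to separate from veratrole
Reagents that add atoms: iodomethane, CI
Why: Williamson mono‑O‑methylation; with one equivalent of MeI the mono‑ether dominates and is separated from neutral veratrole and water‑soluble catechol by acid–base extraction.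

**Step 2**
Reactants: 2 guaiacol
Product: 3 4‑iodo‑2‑methoxyphenol
Conditions: NaI, aq. NaOCl, NaOH, MeOH, 0 °C
Reagents that add atoms: sodium iodide, [Na+].[I-]
Why: Electrophilic aromatic iodination of the phenoxide, which is far more activating than OMe and directs iodine para to O⁻, marking the future C4a.

**Step 3**
Reactants: 3 4‑iodo‑2‑methoxyphenol
Product: 4 4‑iodo‑2‑methoxyphenyl pivalate
Conditions: PivCl, Et3N, DMAP (cat.), CH2Cl2, 0 °C → rt
Reagents that add atoms: pivaloyl chloride, CC(C)(C)C(Cl)=O
Why: DMAP‑catalysed O‑acylation; the pivalate tolerates I/Mg exchange, hydrogenolysis and TFAA, and makes ring A less oxidisable for step 12.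

**Step 4**
Reactants: 5 maleic anhydride (2 equiv)
Product: 6 2,3‑dimethylmaleic anhydride
Conditions: 2‑aminopyridine (0.5 equiv), AcOH, reflux; then 2 M H2SO4, reflux
Reagents that add atoms: none (both C units come from 5; 2‑aminopyridine is released)
Why: Known 2‑aminopyridine‑mediated decarboxylative dimerisation of maleic anhydride (Michael addition/decarboxylation), giving the C1–C4 chain with both methyls.

**Step 5**
Reactants: 6 2,3‑dimethylmaleic anhydride
Product: 7 meso‑(cis)‑2,3‑dimethylsuccinic anhydride [(3R,4S)‑3,4‑dimethyloxolane‑2,5‑dione]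
Conditions: H2 (5 atm), 10% Pd/C, EtOAc, rt; recrystallise
Reagents that add atoms: none
Why: Heterogeneous syn‑hydrogenation delivers both H to one face of the tetrasubstituted alkene, so the methyls end up cis (meso); this is the origin of the 2,3‑cis relationship.

**Step 6**
Reactants: 4 4‑iodo‑2‑methoxyphenyl pivalate; 7 meso‑2,3‑dimethylsuccinic anhydride
Product: 8 (2S,3R)‑4‑[3‑methoxy‑4‑(pivaloyloxy)phenyl]‑2,3‑dimethyl‑4‑oxobutanoic acid
Conditions: 4, i‑PrMgCl·LiCl, THF, −20 °C; Zn(OTf)2; then 7, [Rh(cod)Cl]2 (4 mol %), t‑Bu‑PHOX (8 mol %, enantiomer chosen for the configuration of 8), THF–DMF, 50 °C; aq. HCl; recrystallise (or via the dicyclohexylammonium salt) to raise ee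
Reagents that add atoms: none
Why: Rh‑catalysed enantioselective desymmetrising acyl cross‑coupling (Rh(I) insertion into one enantiotopic anhydride C–O bond, transmetalation from ArZnOTf, reductive elimination); the ligand selects which carbonyl becomes the ketone and so fixes C2 and C3 absolutely, while the cis‑dimethyl relationship is carried over untouched from 7.

**Step 7**
Reactants: 8 keto acid
Product: 9 (2S,3S)‑4‑[3‑methoxy‑4‑(pivaloyloxy)phenyl]‑2,3‑dimethylbutanoic acid
Conditions: H2 (4 atm), 10% Pd/C, AcOH, HClO4 (cat.), 40 °C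
Reagents that add atoms: none
Why: Pd‑catalysed benzylic hydrogenolysis of the aryl ketone (Haworth‑type, via the benzylic alcohol/γ‑lactone); the adjacent C3 centre is not involved and the aryl pivalate is inert (the C3 descriptor changes R→S only through CIP priorities).

**Step 8**
Reactants: 9 acid
Product: 10 (2S,3S)‑6‑methoxy‑2,3‑dimethyl‑7‑(pivaloyloxy)‑3,4‑dihydronaphthalen‑1(2H)‑one (cis‑2,3‑dimethyl)
Conditions: TFAA, TFA, CH2Cl2, 0 °C → rt
Reagents that add atoms: none
Why: Intramolecular Friedel–Crafts acylation via the mixed trifluoroacetic anhydride; attack occurs ortho to the chain and para to OMe (the only unhindered activated site), closing ring B under cold, base‑free conditions that do not enolise C2.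

**Step 9**
Reactants: 1 catechol
Product: 11 veratrole (1,2‑dimethoxybenzene)
Conditions: MeI (2.5 equiv), K2CO3, acetone, reflux
Reagents that add atoms: iodomethane, CI
Why: Exhaustive Williamson O‑methylation.

**Step 10**
Reactants: 11 veratrole
Product: 12 4‑bromo‑1,2‑dimethoxybenzene
Conditions: NBS, MeCN, rt
Reagents that add atoms: N‑bromosuccinimide, O=C1CCC(=O)N1Br
Why: Electrophilic aromatic bromination para to an OMe; positions 4 and 5 are equivalent, so a single mono‑bromide forms.

**Step 11**
Reactants: 12 4‑bromo‑1,2‑dimethoxybenzene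
Product: 13 3,4‑dimethoxyphenylboronic acid
Conditions: n‑BuLi, THF, −78 °C; B(Oi‑Pr)3; 1 M HCl
Reagents that add atoms: triisopropyl borate, CC(C)OB(OC(C)C)OC(C)C; water, O
Why: Li–Br exchange, borate trapping and hydrolysis (standard arylboronic acid synthesis).

**Step 12**
Reactants: 10 tetralone; 13 3,4‑dimethoxyphenylboronic acid (2.0 equiv)
Product: 14 (2S,3S,4R)‑4‑(3,4‑dimethoxyphenyl)‑6‑methoxy‑2,3‑dimethyl‑7‑(pivaloyloxy)‑3,4‑dihydronaphthalen‑1(2H)‑one
Conditions: Cu(MeCN)4PF6 (10 mol %), indane‑bis(oxazoline) ligand (12 mol %, matched antipode), NFSI (1.5 equiv), Li2CO3 (1 equiv), PhCl–CH2Cl2, 30 °C, N2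
Reagents that add atoms: none
Why: Proposed new method: Cu(I) reduces NFSI to Cu(II)–F and •N(SO2Ph)2; this electrophilic N‑radical abstracts a benzylic C4–H (the weakest C–H; the α‑keto C2–H is polarity‑mismatched); Cu(II) transmetalates with ArB(OH)2 and captures the planar C4 radical to give a Cu(III)(aryl)(benzyl) species that reductively eliminates the C4–Ar bond on the face anti to the pseudoaxial 3‑Me (and away from the 2‑Me), giving 3,4‑trans (4R); the ortho‑acyl, OPiv‑deactivated ring disfavours radical‑to‑cation oxidation that would lead to aromatisation to a naphthol; the closest known reaction type is Cu/NFSI radical‑relay benzylic C–H arylation of simple alkylarenes with arylboronic acids, not yet shown with 1,2‑diastereocontrol on a stereodefined, ketone‑bearing tetralone methylene.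

**Step 13**
Reactants: 14 schisandrone O‑pivalate
Product: 15 schisandrone, (2S,3S,4R)‑4‑(3,4‑dimethoxyphenyl)‑7‑hydroxy‑6‑methoxy‑2,3‑dimethyl‑3,4‑dihydronaphthalen‑1(2H)‑one
Conditions: K2CO3 (1.2 equiv), MeOH, 0 °C; pH 7 buffer quench
Reagents that add atoms: none
Why: Methanolysis (transesterification) of the aryl ester is fast at 0 °C because phenoxide is a good leaving group, while enolisation at C2 is slow; the 2‑eq/3‑ax/4‑ax‑aryl arrangement of the cis isomer is also expected to be the comfortable one in the 4‑aryl series.

---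

**Compound list**
1 | catechol | Oc1ccccc1O | starting material
2 | guaiacol | COc1ccccc1O | intermediate
3 | 4‑iodo‑2‑methoxyphenol | COc1cc(I)ccc1O | intermediate
4 | 4‑iodo‑2‑methoxyphenyl pivalate | COc1cc(I)ccc1OC(=O)C(C)(C)C | intermediate
5 | maleic anhydride | O=C1OC(=O)C=C1 | starting material
6 | 2,3‑dimethylmaleic anhydride | CC1=C(C)C(=O)OC1=O | intermediate
7 | meso‑(cis)‑2,3‑dimethylsuccinic anhydride | O=C1[C@@H](C)[C@@H](C)C(=O)O1 | intermediate
8 | (2S,3R)‑4‑[3‑methoxy‑4‑(pivaloyloxy)phenyl]‑2,3‑dimethyl‑4‑oxobutanoic acid | OC(=O)[C@@H](C)[C@@H](C)C(=O)c1ccc(OC(=O)C(C)(C)C)c(OC)c1 | intermediate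
9 | (2S,3S)‑4‑[3‑methoxy‑4‑(pivaloyloxy)phenyl]‑2,3‑dimethylbutanoic acid | OC(=O)[C@@H](C)[C@@H](C)Cc1ccc(OC(=O)C(C)(C)C)c(OC)c1 | intermediate
10 | (2S,3S)‑6‑methoxy‑2,3‑dimethyl‑7‑(pivaloyloxy)‑1‑tetralone | COc1cc2c(cc1OC(=O)C(C)(C)C)C(=O)[C@@H](C)[C@@H](C)C2 | intermediate
11 | veratrole | COc1ccccc1OC | intermediate
12 | 4‑bromo‑1,2‑dimethoxybenzene | COc1ccc(Br)cc1OC | intermediate
13 | 3,4‑dimethoxyphenylboronic acid | COc1ccc(B(O)O)cc1OC | intermediate
14 | schisandrone 7‑O‑pivalate (2S,3S,4R) | COc1cc2c(cc1OC(=O)C(C)(C)C)C(=O)[C@@H](C)[C@@H](C)[C@@H]2c1ccc(OC)c(OC)c1 | intermediate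
15 | schisandrone (2S,3S,4R) | COc1cc2c(cc1O)C(=O)[C@@H](C)[C@@H](C)[C@@H]2c1ccc(OC)c(OC)c1 | target

---

**Total step count:** 13
**Longest linear sequence:** 8 steps (1 → 2 → 3 → 4 → 8 → 9 → 10 → 14 → 15; steps 1, 2, 3, 6, 7, 8, 12, 13)

**Steps most likely to fail, with fallbacks**
1. **Step 12 (new Cu‑catalysed C–H arylation).** Risks are over‑oxidation/aromatisation to the naphthol, low dr, or HAT at the product methine. Fallback (known chemistry): pre‑functionalise and cross‑couple instead of direct C–H arylation. Brominate 10 at C4 (Wohl–Ziegler: NBS, AIBN, PhCF3), then run a Ni/bis(oxazoline)‑catalysed Negishi arylation of the secondary benzylic bromide with 3,4‑dimethoxyphenylzinc iodide (made from 12). This is an established 1,1‑diarylalkane synthesis and has the same anti‑to‑3‑Me radical capture.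
2. **Step 6 (Rh desymmetrising acyl coupling).** Risk is modest ee or yield with the pivalate‑bearing arylzinc. Fallback: separate the asymmetric step from the C–C bond formation. Open 7 with BnOH under cinchona‑alkaloid catalysis to the benzyl hemiester, convert to the acid chloride, and perform a Pd‑catalysed Negishi acylation with the arylzinc from 4. H2/Pd‑C then deoxygenates the ketone and removes the benzyl ester together, rejoining the route at 9.
3. **Step 13 (base deprotection next to the epimerisable C2).** Risk is partial C2 epimerisation or incomplete pivalate cleavage. Fallback: change the protecting‑group strategy. Carry the phenol as a benzyl ether in 4 (lost during the step‑7 hydrogenolysis), acetylate the phenol after cyclisation, run the arylation on the acetate, and remove it at the end under near‑neutral conditions (NH4OAc, aq. MeOH).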